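(The numbers in the tables are simulated for substances that don't exist; the scatter is artificial.)

J in the alpha flask stood flat from 10.0 h to 40.0 h, and this flask had to be judged from that plateau.

| flask | E | temperature | remark | time |
|---|---|---|---|---|
| alpha | 20 mM | 70 °C | the very flask that is asked about, followed so far |  |
| gamma | 40 mM | 65 °C | run made earlier |  |
| flask | 20 mM | 70 °C |  | 40 h |

alpha run (percent of the E charged): time / h: J / % = 4.00: 23.6; 10.0: 26.6; 20.0: 26.6; 30.0: 26.2; 40.0: 27.5

gamma run (percent of the E charged): time / min: J / % = 10.0: 8.5; 30.0: 14.7; 60.0: 15.2; 80.0: 15.4; 120: 13.9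

(readings scatter by 0.5 percentage points)

- ash: change nothing and wait 3.0 d more
- elm: at 40 h add E, 50.0% of the amount charged, then wait 3.0 d
- maple: at 40 h raise the temperature by 25 K, then wait 3.0 d

- J, in percent of the E first charged, at 40 h
- which option adds most J ("none" when 2 percentage points or less is all one gets) (ash / elm / maple / none)
- J present, in percent of the E first charged, after ash
- J present, in percent of the E first charged, after maple

- in percentages every species weighs as the E in it: one D or G counts as two
- for J the G are counted in
- additions bring no volume worth counting
- steps thought possible: E -> J; 2 E -> D; E + J <-> G; J <-> L; E <-> Z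
- in an amount of J, one G counts as one J

I treated J ⇌ L as fast, with its two sides in balance (thermodynamic control), and reckoned with the free share, J over J + L. The plateau readings averaged 0.267 of the charge, and that same number is the share floor, the least free share possible, since the pool J + L cannot exceed the charge. From above, the share and the pool are each bounded by 1. If heat did not lower the share, maple ended between the floor and 1; I could not read that sign from gamma, whose charge also differed. Gamma's lower plateau, near 15.2 per cent at twice the charge and at 65 °C, gave my hand no figure for a ceiling. Elm, reckoned at the alpha yield, added 0.134 of the charge, with the addition itself, 50.0% of the charge, as its ceiling, so I could not rank elm against maple.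

| J, fraction of charge | from below | from above |
|---|---|---|
| now | 0.262 | 0.272 |
| after maple | 0.267 | 1 |

The forecast gave 26.8%, inside my bracket, with a range of 26.2% to 27.4% whose top stands above it, and 27% after ash. For maple it gave 25% (15% to 30%), under my floor, saying “I expect about the same or slightly less”. It chose elm.

The flask gave 26.6% now and 26.6% after ash. Maple gave 52.0%, inside the bracket, and the best option was maple, adding 25 percentage points against 16 points for elm.

    E → J (k = 3.95 × 10⁻⁴ s⁻¹, Ea = 115 kJ mol⁻¹)
    2 E → D (k = 0.0123 M⁻¹ s⁻¹, Ea = 65.0 kJ mol⁻¹)
    E + J ⇌ G, settled at all times (K = 140 M⁻¹, ΔH = 2.00 kJ mol⁻¹)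
    J ⇌ L (K = 1.80, k = 0.00142 s⁻¹, Ea = 95.0 kJ mol⁻¹, ΔH = −60.0 kJ mol⁻¹)
    E ⇌ Z (K = 1.60, k = 2.32 × 10⁻⁴ s⁻¹, Ea = 100 kJ mol⁻¹, ΔH = −21.0 kJ mol⁻¹)
    (constants at 70 °C)

While E lasted, falling to 2.38% at 4.00 h, ring closure ran, with 95% of its turnover done by 8.00 h. J and L kept pace, their relaxation half-life of 0.0872 h being short against 40 h; at 40.0 h the flask held J 26.6% and L 47.8%. That is a pool of 74.4 and a free share of 0.357, above the floor of 0.267. Maple's J, held against that pool, is a share of 0.699.

For a repeat of the flask at 95 °C, the free share from maple, 0.699, times a pool of at most 1 gives a ceiling of 0.699 on J. The computed J is 62.7%, under that ceiling, with L at 27.1%.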